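**Retrosynthetic overview**
1. Target 15 comes from pyrrole 14 by one base-mediated global deprotection (two N-tosyl groups, one methyl ester).
2. The pyrrole ring is formed last, by a proposed new nickel-catalysed ring expansion of azirine 8 (gives N, C2–CO2Me, C3–indole) with the enolisable 1,2-diketone 12 (gives C4–indole, C5–acetyl); it makes the C3–C4 and N–C5 bonds.
3. Azirine 8 (fragment 1) comes from 5-chloroisoxazole 6, isoxazolone 5 and β-ketoester 3, i.e. from 1-tosylindole 1 and methyl malonyl chloride 2.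
4. Diketone 12 (fragment 2) comes from ketal 11, made by palladium-catalysed α-arylation of 3,3-dimethoxybutan-2-one 10 with 3-bromo-1-tosylindole 9.
5. Ring order: both indoles are bought; isoxazole, then azirine, then pyrrole.

Assumption: the target has no stereocentre or stable stereogenic axis (it is achiral), so "single enantiomer" is taken to mean the constitution drawn; tosyl (Ts) = p-toluenesulfonyl.

**Step 1**
Reactants: 1 1-tosyl-1H-indole; 2 methyl 3-chloro-3-oxopropanoate (methyl malonyl chloride)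
Product: 3 methyl 3-oxo-3-(1-tosyl-1H-indol-3-yl)propanoate
Conditions: AlCl3 (2.5 equiv), CH2Cl2, 0 °C to rt
Reagents that add atoms: none
Why: Friedel–Crafts acylation, in which the N-sulfonyl group tempers the indole so the AlCl3-activated acyl chloride attacks only C3 and the β-ketoester product is shielded as its aluminium chelate; no stereocentre is formed.

**Step 2**
Reactants: 3 methyl 3-oxo-3-(1-tosyl-1H-indol-3-yl)propanoate
Product: 5 3-(1-tosyl-1H-indol-3-yl)isoxazol-5(4H)-one, via oxime 4 (not isolated)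
Conditions: NH2OH·HCl (1.5 equiv), NaOAc (1.5 equiv), EtOH/H2O (4:1), 80 °C
Reagents that add atoms: hydroxylamine hydrochloride (NH2OH·HCl), Cl.NO
Why: Classical β-ketoester/hydroxylamine isoxazolone synthesis: ketone oximation gives 4, whose hydroxyl displaces methoxide from the ester to close the ring, and the acetate buffer leaves the N-tosyl group intact.

**Step 3**
Reactants: 5 3-(1-tosyl-1H-indol-3-yl)isoxazol-5(4H)-one
Product: 6 5-chloro-3-(1-tosyl-1H-indol-3-yl)isoxazole
Conditions: POCl3 (solvent), Et3N (1.0 equiv), 75 °C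
Reagents that add atoms: phosphoryl chloride (POCl3), O=P(Cl)(Cl)Cl
Why: Deoxychlorination through the 5-hydroxyisoxazole tautomer (O-phosphorylation, then addition–elimination by chloride) aromatises the ring; sulfonamide and indole are inert to POCl3.

**Step 4**
Reactants: 6 5-chloro-3-(1-tosyl-1H-indol-3-yl)isoxazole
Product: 8 methyl 3-(1-tosyl-1H-indol-3-yl)-2H-azirine-2-carboxylate (racemic), via azirine acid chloride 7 (not isolated)
Conditions: FeCl2 (anhydrous, 20 mol%), MeCN, rt; then MeOH (3 equiv), 2-methylpyridine (1.1 equiv), 0 °C to rt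
Reagents that add atoms: methanol, CO
Why: Isoxazole–azirine isomerisation, in which FeCl2 (divalent iron) cleaves the weak N–O bond and the vinylnitrenoid recloses to acid chloride 7, followed by acyl substitution with methanol and a hindered pyridine base; the C2 stereocentre of 8 forms racemic, which does not matter because it becomes an aromatic carbon in step 7.

**Step 5**
Reactants: 9 3-bromo-1-tosyl-1H-indole; 10 3,3-dimethoxybutan-2-one
Product: 11 3,3-dimethoxy-1-(1-tosyl-1H-indol-3-yl)butan-2-one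
Conditions: Pd2(dba)3 (2 mol%), Xantphos (5 mol%), K3PO4 (2.5 equiv), 10 (2 equiv), toluene, 90 °C
Reagents that add atoms: none
Why: Buchwald–Hartwig-type ketone α-arylation on zerovalent palladium: the ketal carbon allows enolisation only at the methyl group of 10, its bulk disfavours a second arylation, and the mild base K3PO4 spares the N-tosyl group.

**Step 6**
Reactants: 11 3,3-dimethoxy-1-(1-tosyl-1H-indol-3-yl)butan-2-one
Product: 12 1-(1-tosyl-1H-indol-3-yl)butane-2,3-dione
Conditions: TFA/H2O (9:1), CH2Cl2, 0 °C to rt; used crude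
Reagents that add atoms: water, O
Why: Acid-catalysed ketal hydrolysis (oxocarbenium ion captured by water) unveils the second carbonyl, the deactivated N-tosylindole survives TFA, and 12 (largely its conjugated enol) is used at once to avoid self-condensation.

**Step 7**
Reactants: 8 methyl 3-(1-tosyl-1H-indol-3-yl)-2H-azirine-2-carboxylate; 12 1-(1-tosyl-1H-indol-3-yl)butane-2,3-dione
Product: 14 methyl 5-acetyl-3,4-bis(1-tosyl-1H-indol-3-yl)-1H-pyrrole-2-carboxylate, via aziridine adduct 13 (not isolated)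
Conditions: NiCl2·6H2O (15 mol%), 12 (1.3 equiv), MeCN, 60 °C, N2
Reagents that add atoms: none
Why: Proposed new method: a divalent-nickel enolate annulation in which an enolisable 1,2-diketone replaces the usual 1,3-dicarbonyl partner — NiCl2·6H2O O,O-chelates the conjugated enol of 12 as a five-membered chelate, its benzylic carbon adds to the nickel-activated C=N carbon of azirine 8 to give NH-aziridine 13, the aziridine nitrogen attacks the adjacent carbonyl (the only one that can close a five-membered ring), strain-driven cleavage of the N–C3 bond expands the ring and loss of water aromatises it, so ester (C2), both indoles (C3, C4) and acetyl (C5) are placed without regiochemical ambiguity and the azirine stereocentre is erased; the closest known reaction type is the nickel- or copper-catalysed ring expansion of 2H-azirine-2-carboxylates with 1,3-diketones or β-ketoesters to 4-acylpyrrole-2-carboxylates.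

**Step 8**
Reactants: 14 methyl 5-acetyl-3,4-bis(1-tosyl-1H-indol-3-yl)-1H-pyrrole-2-carboxylate
Product: 15 5-acetyl-3,4-di(1H-indol-3-yl)-1H-pyrrole-2-carboxylic acid
Conditions: KOH (10 equiv), 1,4-dioxane/H2O (2:1), 80 °C; then 1 M HCl, 0 °C, to pH 3
Reagents that add atoms: potassium hydroxide (KOH), [K+].[OH-]
Why: Ester saponification and nucleophilic cleavage of both indole N-sulfonyl groups (indolide is a good leaving group) run in one pot, the methanol-free medium avoids N-methylation by methyl tosylate, the acetylpyrrole is stable as its pyrrolide, and cold acidification avoids decarboxylation; 15 has no stereocentre.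

**Compound list**
1 | 1-tosyl-1H-indole | Cc1ccc(S(=O)(=O)n2ccc3ccccc32)cc1 | starting material
2 | methyl 3-chloro-3-oxopropanoate (methyl malonyl chloride) | COC(=O)CC(=O)Cl | starting material
3 | methyl 3-oxo-3-(1-tosyl-1H-indol-3-yl)propanoate | COC(=O)CC(=O)c1cn(S(=O)(=O)c2ccc(C)cc2)c2ccccc12 | intermediate
4 | methyl 3-(hydroxyimino)-3-(1-tosyl-1H-indol-3-yl)propanoate (oxime, E/Z mixture, not isolated) | COC(=O)CC(=NO)c1cn(S(=O)(=O)c2ccc(C)cc2)c2ccccc12 | intermediate
5 | 3-(1-tosyl-1H-indol-3-yl)isoxazol-5(4H)-one | O=C1CC(c2cn(S(=O)(=O)c3ccc(C)cc3)c3ccccc23)=NO1 | intermediate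
6 | 5-chloro-3-(1-tosyl-1H-indol-3-yl)isoxazole | Clc1cc(-c2cn(S(=O)(=O)c3ccc(C)cc3)c3ccccc23)no1 | intermediate
7 | 3-(1-tosyl-1H-indol-3-yl)-2H-azirine-2-carbonyl chloride (racemic, not isolated) | O=C(Cl)C1N=C1c1cn(S(=O)(=O)c2ccc(C)cc2)c2ccccc12 | intermediate
8 | methyl 3-(1-tosyl-1H-indol-3-yl)-2H-azirine-2-carboxylate (racemic) | COC(=O)C1N=C1c1cn(S(=O)(=O)c2ccc(C)cc2)c2ccccc12 | intermediate
9 | 3-bromo-1-tosyl-1H-indole | Cc1ccc(S(=O)(=O)n2cc(Br)c3ccccc32)cc1 | starting material
10 | 3,3-dimethoxybutan-2-one | CC(=O)C(C)(OC)OC | starting material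
11 | 3,3-dimethoxy-1-(1-tosyl-1H-indol-3-yl)butan-2-one | COC(C)(OC)C(=O)Cc1cn(S(=O)(=O)c2ccc(C)cc2)c2ccccc12 | intermediate
12 | 1-(1-tosyl-1H-indol-3-yl)butane-2,3-dione (in equilibrium with its conjugated enol) | CC(=O)C(=O)Cc1cn(S(=O)(=O)c2ccc(C)cc2)c2ccccc12 | intermediate
13 | methyl 3-[2,3-dioxo-1-(1-tosyl-1H-indol-3-yl)butyl]-3-(1-tosyl-1H-indol-3-yl)aziridine-2-carboxylate (diastereomer mixture, not isolated) | COC(=O)C1NC1(c1cn(S(=O)(=O)c2ccc(C)cc2)c2ccccc12)C(C(=O)C(C)=O)c1cn(S(=O)(=O)c2ccc(C)cc2)c2ccccc12 | intermediate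
14 | methyl 5-acetyl-3,4-bis(1-tosyl-1H-indol-3-yl)-1H-pyrrole-2-carboxylate | COC(=O)c1[nH]c(C(C)=O)c(-c2cn(S(=O)(=O)c3ccc(C)cc3)c3ccccc23)c1-c1cn(S(=O)(=O)c2ccc(C)cc2)c2ccccc12 | intermediate
15 | 5-acetyl-3,4-di(1H-indol-3-yl)-1H-pyrrole-2-carboxylic acid | CC(=O)c1[nH]c(C(=O)O)c(-c2c[nH]c3ccccc23)c1-c1c[nH]c2ccccc12 | target

**Step count and risks**
Total steps: 8. Longest linear sequence: 6 (steps 1, 2, 3, 4, 7, 8, from 1-tosylindole).

Most likely to fail, first: step 7, the proposed new annulation. The hindered enol of 12 may add too slowly to the electron-rich, hindered azirine, so that azirine dimerisation or self-condensation of 12 wins. The fallback uses only known chemistry, sets out from 9 and comes back at 14. Miyaura borylation of 9 (B2pin2, Pd(dppf)Cl2, KOAc, dioxane, 90 °C) gives 3-(4,4,5,5-tetramethyl-1,3,2-dioxaborolan-2-yl)-1-tosyl-1H-indole F1. Twofold Suzuki–Miyaura coupling of F1 (2.4 equiv) with commercial 3,4-dibromo-1-(triisopropylsilyl)-1H-pyrrole (Pd(PPh3)4, aqueous Na2CO3, DME, 85 °C) gives 3,3'-[1-(triisopropylsilyl)-1H-pyrrole-3,4-diyl]bis(1-tosyl-1H-indole) F2. Desilylation (Bu4NF, THF, 0 °C) gives 3,3'-(1H-pyrrole-3,4-diyl)bis(1-tosyl-1H-indole) F3. α-Acylation with trichloroacetyl chloride (2,6-lutidine, CH2Cl2, rt) gives 2,2,2-trichloro-1-[3,4-bis(1-tosyl-1H-indol-3-yl)-1H-pyrrol-2-yl]ethan-1-one F4. Haloform-type methanolysis (MeOH, Et3N, rt) gives methyl 3,4-bis(1-tosyl-1H-indol-3-yl)-1H-pyrrole-2-carboxylate F5. Friedel–Crafts acetylation at the only free pyrrole carbon (Ac2O, BF3·OEt2, CH2Cl2, 0 °C to rt) then gives 14, and step 8 follows unchanged.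

Second: step 4. The azirine acid chloride 7 or the indolyl azirine 8 may decompose, or the iron-mediated ring contraction may stall on this electron-rich isoxazole. The fallback sets out from 3 and comes back at 8 by a Neber reaction instead of an isoxazole isomerisation. Oxime 4 is made and this time isolated (NH2OH·HCl, pyridine, EtOH, rt, stopped before ring closure). O-Tosylation (TsCl, pyridine, CH2Cl2, 0 °C) gives methyl 3-(1-tosyl-1H-indol-3-yl)-3-[(tosyloxy)imino]propanoate F6. Et3N (CH2Cl2, 0 °C to rt) then effects 1,3-elimination and ring closure to azirine 8.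

Third: step 5. Oxidative addition to the hindered 3-bromoindole may be sluggish under weak-base conditions, or diarylation may occur. The fallback sets out from 9 and comes back at 12, by-passing 11 and step 6. Heck reaction of 9 with but-3-en-2-ol (Pd(OAc)2, P(o-tol)3, Bu4NCl, NaHCO3, DMF, 90 °C) gives 4-(1-tosyl-1H-indol-3-yl)butan-2-one F7. Acid-catalysed α-nitrosation at the methylene next to the ketone (isoamyl nitrite, HCl, Et2O, 0 °C) gives 3-(hydroxyimino)-4-(1-tosyl-1H-indol-3-yl)butan-2-one F8. Transoximation with aqueous formaldehyde/HCl (THF, rt) releases diketone 12.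

**Further compounds**
F1 | step 7 | 3-(4,4,5,5-tetramethyl-1,3,2-dioxaborolan-2-yl)-1-tosyl-1H-indole | Cc1ccc(S(=O)(=O)n2cc(B3OC(C)(C)C(C)(C)O3)c3ccccc32)cc1
F2 | step 7 | 3,3'-[1-(triisopropylsilyl)-1H-pyrrole-3,4-diyl]bis(1-tosyl-1H-indole) | CC(C)[Si](C(C)C)(C(C)C)n1cc(-c2cn(S(=O)(=O)c3ccc(C)cc3)c3ccccc23)c(-c2cn(S(=O)(=O)c3ccc(C)cc3)c3ccccc23)c1
F3 | step 7 | 3,3'-(1H-pyrrole-3,4-diyl)bis(1-tosyl-1H-indole) | c1[nH]cc(-c2cn(S(=O)(=O)c3ccc(C)cc3)c3ccccc23)c1-c1cn(S(=O)(=O)c2ccc(C)cc2)c2ccccc12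
F4 | step 7 | 2,2,2-trichloro-1-[3,4-bis(1-tosyl-1H-indol-3-yl)-1H-pyrrol-2-yl]ethan-1-one | O=C(c1[nH]cc(-c2cn(S(=O)(=O)c3ccc(C)cc3)c3ccccc23)c1-c1cn(S(=O)(=O)c2ccc(C)cc2)c2ccccc12)C(Cl)(Cl)Cl
F5 | step 7 | methyl 3,4-bis(1-tosyl-1H-indol-3-yl)-1H-pyrrole-2-carboxylate | COC(=O)c1[nH]cc(-c2cn(S(=O)(=O)c3ccc(C)cc3)c3ccccc23)c1-c1cn(S(=O)(=O)c2ccc(C)cc2)c2ccccc12
F6 | step 4 | methyl 3-(1-tosyl-1H-indol-3-yl)-3-[(tosyloxy)imino]propanoate | COC(=O)CC(=NOS(=O)(=O)c1ccc(C)cc1)c1cn(S(=O)(=O)c2ccc(C)cc2)c2ccccc12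
F7 | step 5 | 4-(1-tosyl-1H-indol-3-yl)butan-2-one | CC(=O)CCc1cn(S(=O)(=O)c2ccc(C)cc2)c2ccccc12
F8 | step 5 | 3-(hydroxyimino)-4-(1-tosyl-1H-indol-3-yl)butan-2-one | CC(=O)C(=NO)Cc1cn(S(=O)(=O)c2ccc(C)cc2)c2ccccc12
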